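Briarane numbering is used (C1: methyl-bearing ring-fusion carbon; C10: ring-fusion CH; C11–C14: rest of ring A; C20: methylidene carbon). Ring A is assembled in one operation by a catalytic enantioselective Diels–Alder reaction that forms C10–C11 and C1–C14: a 1-silyloxy vinylallene (C14=C13–C12=C11=C20) adds to ethyl (E)-3-formylcrotonate (C2–C1(Me)=C10–C9). The step exploits the trans relation of Me-15 on C1 and H-10 (E dienophile), the cis relation of O-14 and C2 (endo rule) and the C11=C20 methylidene (remaining allene π bond). The ten-membered ring then follows from chelation-controlled additions at C2 and C9, an enol ether oxidation, a samarium Reformatsky lactonisation and ring-closing metathesis at C5=C6, with the methylidene masked meanwhile as an allylic aryl ether.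

Key step: step 3

Remark on numbering: C2–C9 run round the ten-membered ring, the lactone is C7–O–C19(=O)–C17(Me-18)–C8, and α/β refer to ring A drawn with Me-15 up (β).
Assumption: the (R)-configured oxazaborolidinium ion is specified from the accepted model for 2-substituted enals (aldehyde bound to boron, diene on the face remote from the aryl groups); the antipodal catalyst would be taken if the sense proved opposite.
Assumption: penta-3,4-dien-1-ol, ethyl (E)-3-methyl-4-oxobut-2-enoate, 4-bromo-2-methylbut-1-ene and (E)-1-methoxybuta-1,3-diene are purchased.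

Step 1
Reactants: 1 penta-3,4-dien-1-ol
Product: 2 penta-3,4-dienal
Conditions: Dess–Martin periodinane, NaHCO3, CH2Cl2, 0 °C; used as a cold solution
Reagents that add atoms: none
Why: Dess–Martin oxidation of the primary alcohol under buffered, non-enolising conditions, so that the β,γ-allenyl aldehyde does not isomerise into conjugation.

Step 2
Reactants: 2 penta-3,4-dienal
Product: 3 (E)-triisopropyl(penta-1,3,4-trien-1-yloxy)silane
Conditions: i-Pr3SiOTf, Et3N, Et2O, −78 → 0 °C; E isomer enriched on Et3N-deactivated silica
Reagents that add atoms: triisopropylsilyl triflate, CC(C)[Si](OS(=O)(=O)C(F)(F)F)(C(C)C)C(C)C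
Why: Soft enolisation (silyl triflate/amine) and O-silylation give the conjugated dienol ether as an E/Z mixture; only its E isomer can reach the s-cis geometry needed in step 3, so residual Z material is inert there.

Step 3
Reactants: 3 (E)-triisopropyl(penta-1,3,4-trien-1-yloxy)silane; 4 ethyl (E)-3-methyl-4-oxobut-2-enoate
Product: 5 ethyl (1S,5S,6R)-6-formyl-6-methyl-2-methylidene-5-(triisopropylsilyloxy)cyclohex-3-ene-1-carboxylate
Conditions: (R)-3,3-diphenyl-1-(o-tolyl)tetrahydropyrrolo[1,2-c][1,3,2]oxazaborole (20 mol %) protonated with (CF3SO2)2NH (18 mol %), CH2Cl2, −78 → −40 °C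
Reagents that add atoms: none
Why: Concerted but asynchronous suprafacial [4+2] cycloaddition of the s-cis diene C14=C13–C12=C11 of 3 onto the C1=C10 alkene of 4, whose formyl group is bound to the chiral boron Lewis acid; the closest known reaction types are the oxazaborolidinium-catalysed enantioselective Diels–Alder reaction of 2-substituted enals with 1-silyloxydienes and the Diels–Alder reaction of vinylallenes. Ring A closes by intermolecular [4π+2π] cycloaddition, both σ bonds (C10–C11 leading, C1–C14 lagging) arising in one transition state. The trans relation of Me-15 and H-10 is carried over stereospecifically from the E geometry of 4, the cis relation of O-14 and the formyl carbon C2 comes from the formyl-endo approach to the E-configured silyloxy terminus, and the absolute configuration at C1, C10 and C14 comes from shielding of one enal face by the aryl groups of the catalyst. Regioselectivity (the silyloxy-remote allene carbon C11 to the formyl β-carbon C10) is secured by the matched polarisation of the donor diene and the Lewis acid-bound enal, which outweighs the β-ester. Periselectivity is secured because the terminal allene π bond lies orthogonal to the diene, so it stays behind as the C11=C20 methylidene.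

Step 4
Reactants: 5 Diels–Alder adduct
Product: 6 ethyl (1S,5S,6R)-6-formyl-5-hydroxy-6-methyl-2-methylidenecyclohex-3-ene-1-carboxylate
Conditions: HF·pyridine, pyridine, THF, 0 °C → rt
Reagents that add atoms: none
Why: Fluoride-mediated cleavage of the allylic silyl ether under buffered, non-basic conditions, which avoids retro-aldol cleavage of the β-hydroxy aldehyde and frees O-14 for chelation and for directing the epoxidation.

Step 5
Reactants: 6 hydroxy aldehyde
Product: 8 (2S)-lactone alcohol (trans-fused γ-lactone O-2–C9(=O), 3-methylbut-3-enyl chain on C2, 14α-OH, 11(20),12-diene), via dihydroxy ester 7 (not isolated)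
Conditions: CH2=C(CH3)CH2CH2MgBr (from 4-bromo-2-methylbut-1-ene, Mg, THF; 2.3 equiv), THF, −78 °C, inverse addition; aq NH4Cl at −78 °C; then PPTS (cat.), CH2Cl2, rt
Reagents that add atoms: 4-bromo-2-methylbut-1-ene (as its Grignard reagent), C=C(C)CCBr
Why: Grignard addition to the formyl group under 1,3-chelation control (Cram–Reetz type: the magnesium alkoxide at O-14 ties the aldehyde oxygen into a six-membered chelate and the nucleophile enters from the face of Me-15, away from C10), which should set C2 as S, followed by 5-exo-trig lactonisation of the C2 hydroxyl onto the trans-disposed ester, which stores C9 at the acid oxidation level.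

Step 6
Reactants: 8 lactone alcohol
Product: 9 12α,13α-epoxy alcohol
Conditions: VO(acac)2 (5 mol %), t-BuOOH, CH2Cl2, 0 °C
Reagents that add atoms: tert-butyl hydroperoxide, CC(C)(C)OO
Why: Hydroxyl-directed vanadium-catalysed epoxidation: the pseudoaxial 14α-hydroxyl delivers the oxidant to its own face of the adjacent C12=C13 bond only, so the epoxide is α and the non-allylic alkenes are left.

Step 7
Reactants: 9 epoxy alcohol
Product: 10 13α,14α-diol with C11=C12 alkene and C20 p-methoxyphenyl ether
Conditions: Pd2(dba)3·CHCl3 (2.5 mol %), PPh3 (10 mol %), 4-methoxyphenol (1.3 equiv), THF, rt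
Reagents that add atoms: 4-methoxyphenol, COc1ccc(O)cc1
Why: Tsuji–Trost opening of a vinyl epoxide: zerovalent palladium ionises the allylic C12–O bond, the phenoxide attacks the unhindered primary terminus C20 (1,4-addition), the untouched C13–O bond keeps O-13 cis to O-14, and the methylidene is parked as an inert ring trisubstituted alkene so that it cannot close a six-membered ring with the later C7 vinyl group in step 14.

Step 8
Reactants: 10 diol lactone
Product: 11 lactol (anomeric mixture at C9)
Conditions: i-Bu2AlH (3.5 equiv), CH2Cl2/THF, −78 °C; Rochelle salt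
Reagents that add atoms: none
Why: Partial reduction of the γ-lactone to the lactol (tetrahedral aluminate stable at −78 °C), the free hydroxyls being carried as aluminium alkoxides and the aryl allyl ether being inert.

Step 9
Reactants: 11 lactol
Product: 12 (2S,9S)-tetraol carrying the (E)-2-methoxybuta-1,3-dienyl unit C8(OMe)=C7H–C6H=CH2 on C9
Conditions: (E)-1-methoxybuta-1,3-diene, s-BuLi, THF, −78 °C (1-lithio diene, 5 equiv); then 11, −78 → −20 °C; aq NaHCO3
Reagents that add atoms: (E)-1-methoxybuta-1,3-diene (as its 1-lithio derivative), CO/C=C/C=C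
Why: Addition of an α-lithiated enol ether (acyl anion equivalent, lithiated with retention of geometry so that C9 ends cis to the vinyl group) to the open hydroxy aldehyde form of the lactol under chelation control (Cram chelate type: the lithium alkoxides at O-2 and O-14 hold the C9 carbonyl oxygen syn to C1, so attack comes from the side of H-10), which should set C9 as S.

Step 10
Reactants: 12 tetraol
Product: 13 tetraacetate (OAc at C2, C9, C13, C14)
Conditions: Ac2O, DMAP, pyridine, CH2Cl2, 0 °C → rt
Reagents that add atoms: acetic anhydride, CC(=O)OC(C)=O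
Why: DMAP-catalysed acetylation of the four secondary hydroxyls under basic conditions that leave the acid-labile methoxydiene intact.

Step 11
Reactants: 13 tetraacetate
Product: 15 (7S)-α-hydroxy ketone (C8=O, C7–OH, C7 vinyl), via methoxy epoxide 14 (not isolated)
Conditions: dimethyldioxirane (1.05 equiv, acetone), CH2Cl2, −78 → −40 °C; then pH 7 phosphate buffer, 0 °C
Reagents that add atoms: dimethyldioxirane, CC1(C)OO1; water, O
Why: Rubottom-type oxidation of the enol ether: the electrophilic dioxirane picks the most electron-rich alkene, A(1,3) strain with the cis vinyl group fixes H-9 in the alkene plane so that attack comes anti to the bulky C10 (syn to the acetoxy group), which should set C7 as S, and hydrolytic collapse of the methoxy epoxide gives the C8 ketone.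

Step 12
Reactants: 15 hydroxy ketone
Product: 16 C7 2-bromopropanoate (mixture at the CHBr carbon)
Conditions: 2-bromopropanoyl bromide, pyridine, CH2Cl2, −40 → 0 °C
Reagents that add atoms: 2-bromopropanoyl bromide, CC(Br)C(Br)=O
Why: Esterification of the only free hydroxyl (O-7) with an acid bromide and pyridine at low temperature, mild enough not to enolise the α-hydroxy ketone; the CHBr epimers converge in step 13.

Step 13
Reactants: 16 bromo ester
Product: 17 (7S,8S,17R)-β-hydroxy-γ-lactone (ring-opened at C5/C6)
Conditions: SmI2 (2.2 equiv), THF, −78 °C; pH 7 buffer at −78 °C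
Reagents that add atoms: none
Why: Intramolecular samarium Reformatsky reaction (5-exo-trig aldol closure): SmI2 reduces the α-bromo ester faster than the ketone and the trivalent samarium enolate adds to the C8 ketone within a chelate, O-7 delivering C17 to the carbonyl face on which the C7 vinyl group lies anti to C9 (should set 8S) with the enolate methyl pointing away from C7 and C9 (should set 17R, the isomer also favoured on equilibration).

Step 14
Reactants: 17 hydroxy lactone
Product: 18 ten-membered (5Z)-ring compound with C20 p-methoxyphenyl ether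
Conditions: second-generation Hoveyda–Grubbs catalyst (15 mol %), toluene (1 mM), 80 °C, Ar sparge
Reagents that add atoms: none
Why: Ring-closing metathesis between the C7 vinyl group and the 1,1-disubstituted C5 alkene closes the ten-membered ring with loss of ethene, the ring size enforcing the Z trisubstituted C5=C6 alkene and the ring A alkene being inert.

Step 15
Reactants: 18 aryl ether
Product: 19 primary allylic alcohol (C20–OH, C11=C12)
Conditions: (NH4)2Ce(NO3)6, MeCN/H2O (4:1), 0 °C
Reagents that add atoms: none
Why: Oxidative cleavage of the p-methoxyphenyl ether by ceric ammonium nitrate (aryl group oxidised to benzoquinone), which frees the C20 hydroxyl without touching acetates, lactone or the tertiary hydroxyl.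

Step 16
Reactants: 19 allylic alcohol
Product: 22 frajunolide E, via sulfonylhydrazine 20 (not isolated), via allylic diazene 21 (not isolated)
Conditions: PPh3, diethyl azodicarboxylate, 2-nitrobenzenesulfonyl hydrazide, THF, −30 °C → rt
Reagents that add atoms: none
Why: Reductive 1,3-transposition of the primary allylic alcohol: Mitsunobu displacement by the sulfonyl hydrazide, loss of sulfinic acid to the monoalkyl diazene and retro-ene loss of N2 deliver hydrogen to C12 and move the alkene to C11=C20, the tertiary C8 hydroxyl being inert to the Mitsunobu reaction.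

Compound list
1 | penta-3,4-dien-1-ol | C=C=CCCO | starting material
2 | penta-3,4-dienal | C=C=CCC=O | intermediate
3 | (E)-triisopropyl(penta-1,3,4-trien-1-yloxy)silane | C=C=C/C=C/O[Si](C(C)C)(C(C)C)C(C)C | intermediate
4 | ethyl (E)-3-methyl-4-oxobut-2-enoate | CCOC(=O)/C=C(\C)C=O | starting material
5 | ethyl (1S,5S,6R)-6-formyl-6-methyl-2-methylidene-5-(triisopropylsilyloxy)cyclohex-3-ene-1-carboxylate | C=C1C=C[C@H](O[Si](C(C)C)(C(C)C)C(C)C)[C@](C)(C=O)[C@H]1C(=O)OCC | intermediate
6 | ethyl (1S,5S,6R)-6-formyl-5-hydroxy-6-methyl-2-methylidenecyclohex-3-ene-1-carboxylate | C=C1C=C[C@H](O)[C@](C)(C=O)[C@H]1C(=O)OCC | intermediate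
7 | dihydroxy ester: 6 with the formyl group converted into the (S)-1-hydroxy-4-methylpent-4-enyl group (C2–C5) | C=C1C=C[C@H](O)[C@](C)([C@@H](O)CCC(C)=C)[C@H]1C(=O)OCC | intermediate (not isolated)
8 | lactone alcohol: trans-fused γ-lactone from O-2 to C9, (2S) 3-methylbut-3-enyl chain, 1β-methyl, 10α-H, 14α-OH, 11(20),12-diene | C=C1C=C[C@H](O)[C@]2(C)[C@H](CCC(C)=C)OC(=O)[C@@H]12 | intermediate
9 | 12α,13α-epoxide of 8 (epoxide cis to 14α-OH, C11=C20 retained) | C=C1[C@@H]3O[C@@H]3[C@H](O)[C@]2(C)[C@H](CCC(C)=C)OC(=O)[C@@H]12 | intermediate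
10 | lactone diol: 13α,14α-diol, C11=C12 alkene, C20 p-methoxyphenyl ether | COc1ccc(OCC3=C[C@H](O)[C@H](O)[C@]2(C)[C@H](CCC(C)=C)OC(=O)[C@@H]32)cc1 | intermediate
11 | lactol of 10 (C9 hemiacetal, anomeric mixture) | COc1ccc(OCC3=C[C@H](O)[C@H](O)[C@]2(C)[C@H](CCC(C)=C)OC(O)[C@@H]32)cc1 | intermediate
12 | (2S,9S)-tetraol: 2,9,13α,14α-tetrahydroxy, C9 bearing the (E)-2-methoxybuta-1,3-dienyl unit (C9 cis to vinyl) | COc1ccc(OCC2=C[C@H](O)[C@H](O)[C@](C)([C@@H](O)CCC(C)=C)[C@H]2[C@H](O)/C(OC)=C\C=C)cc1 | intermediate
13 | tetraacetate of 12 | COc1ccc(OCC2=C[C@H](OC(C)=O)[C@H](OC(C)=O)[C@](C)([C@@H](OC(C)=O)CCC(C)=C)[C@H]2[C@H](OC(C)=O)/C(OC)=C\C=C)cc1 | intermediate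
14 | methoxy epoxide of 13 at C7–C8 (oxygen syn to the C9 acetoxy face) | COc1ccc(OCC2=C[C@H](OC(C)=O)[C@H](OC(C)=O)[C@](C)([C@@H](OC(C)=O)CCC(C)=C)[C@H]2[C@H](OC(C)=O)[C@@]3(OC)O[C@H]3C=C)cc1 | intermediate (not isolated)
15 | (7S)-hydroxy ketone: C8 ketone, C7 hydroxyl and vinyl, four acetates | COc1ccc(OCC2=C[C@H](OC(C)=O)[C@H](OC(C)=O)[C@](C)([C@@H](OC(C)=O)CCC(C)=C)[C@H]2[C@H](OC(C)=O)C(=O)[C@@H](O)C=C)cc1 | intermediate
16 | 2-bromopropanoate of 15 at O-7 (mixture at CHBr) | COc1ccc(OCC2=C[C@H](OC(C)=O)[C@H](OC(C)=O)[C@](C)([C@@H](OC(C)=O)CCC(C)=C)[C@H]2[C@H](OC(C)=O)C(=O)[C@@H](OC(=O)C(C)Br)C=C)cc1 | intermediate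
17 | (7S,8S,17R)-hydroxy lactone: 8-hydroxy-17-methyl γ-lactone with C7 vinyl, diene for ring closure | COc1ccc(OCC2=C[C@H](OC(C)=O)[C@H](OC(C)=O)[C@](C)([C@@H](OC(C)=O)CCC(C)=C)[C@H]2[C@H](OC(C)=O)[C@]3(O)[C@@H](C)C(=O)O[C@H]3C=C)cc1 | intermediate
18 | ten-membered (5Z)-ring compound: frajunolide E skeleton with C11=C12 alkene and C20 p-methoxyphenyl ether | COc1ccc(OCC4=C[C@H](OC(C)=O)[C@H](OC(C)=O)[C@]2(C)[C@@H](OC(C)=O)CC/C(C)=C\[C@@H]3OC(=O)[C@H](C)[C@@]3(O)[C@@H](OC(C)=O)[C@@H]42)cc1 | intermediate
19 | C20 primary allylic alcohol (C11=C12) | OCC4=C[C@H](OC(C)=O)[C@H](OC(C)=O)[C@]2(C)[C@@H](OC(C)=O)CC/C(C)=C\[C@@H]3OC(=O)[C@H](C)[C@@]3(O)[C@@H](OC(C)=O)[C@@H]42 | intermediate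
20 | N-(C20-allyl)-N-(2-nitrophenylsulfonyl)hydrazine | NN(CC4=C[C@H](OC(C)=O)[C@H](OC(C)=O)[C@]2(C)[C@@H](OC(C)=O)CC/C(C)=C\[C@@H]3OC(=O)[C@H](C)[C@@]3(O)[C@@H](OC(C)=O)[C@@H]42)S(=O)(=O)c1ccccc1[N+](=O)[O-] | intermediate (not isolated)
21 | C20 monoalkyl diazene | N=NCC4=C[C@H](OC(C)=O)[C@H](OC(C)=O)[C@]2(C)[C@@H](OC(C)=O)CC/C(C)=C\[C@@H]3OC(=O)[C@H](C)[C@@]3(O)[C@@H](OC(C)=O)[C@@H]42 | intermediate (not isolated)
22 | frajunolide E | C=C1C[C@H](OC(C)=O)[C@H](OC(C)=O)[C@]2(C)[C@@H](OC(C)=O)CC/C(C)=C\[C@@H]3OC(=O)[C@H](C)[C@@]3(O)[C@@H](OC(C)=O)[C@@H]12 | target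

Total step count: 16. Longest linear sequence: 16 steps (1 → 22).

Steps most likely to fail

Step 3. The acid-labile allenyl silyl dienol ether may be protodesilylated or add to the formyl group under the strongly acidic boron catalyst, or the enal faces may be poorly discriminated. The fallback replaces the chiral catalyst by a covalent chiral controller on the diene oxygen and sets out from 2. Acylation of 2 with (R)-2-methoxy-2-phenylacetyl chloride (Et3N, DMAP, CH2Cl2, −20 °C) gives (E)-penta-1,3,4-trienyl (R)-2-methoxy-2-phenylacetate F1. Cycloaddition of F1 with 4 (BF3·OEt2, toluene, −78 °C, or thermally) should give the mandelate-bearing cycloadduct F2 with the same regio- and endo-selectivity, its diastereomers being separable by chromatography. Mild methanolysis of the activated α-alkoxy ester (K2CO3, MeOH, −10 °C) comes back to the route at 6. The (R)-acid is proposed; its antipode would be used if the sense of induction required it.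

Step 13. Single-electron reduction of the ketone with cleavage of its α-acyloxy C–O bonds may compete with enolate formation, or the aldol may close on the wrong carbonyl face. The fallback uses a non-reducing intermolecular zinc enolate and sets out from 15. The Reformatsky reagent from ethyl 2-bromopropanoate (Zn, THF, 0 °C) should add to the C8 ketone within the zinc chelate of the C7 hydroxyl, anti to the vinyl group, to give the open β-hydroxy ester F3. Lactonisation onto O-7 (PPTS, CH2Cl2) and, if needed, equilibration at C17 (DBU) come back at 17.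

Step 14. Intermolecular cross-metathesis (oligomerisation) may outrun closure of the strained ten-membered ring, the rigid lactone holding C6 away from C5. The fallback closes the ring before the lactone is built and sets out from 15. Ring-closing metathesis of the flexible hydroxy ketone, whose free allylic hydroxyl assists the catalyst (second-generation Hoveyda–Grubbs catalyst, CH2Cl2, 40 °C, 1 mM), should give the ten-membered hydroxy ketone F4. Acylation with 2-bromopropanoyl bromide and pyridine gives the bromo ester F5, and SmI2 (THF, −78 °C) then closes the lactone across the ring, coming back at 18.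

Further compounds
F1 | step 3 | (E)-penta-1,3,4-trienyl (R)-2-methoxy-2-phenylacetate | C=C=C/C=C/OC(=O)[C@H](OC)c1ccccc1
F2 | step 3 | cycloadduct carrying the (R)-2-methoxy-2-phenylacetate on O-14 (otherwise as 5) | C=C1C=C[C@H](OC(=O)[C@H](OC)c2ccccc2)[C@](C)(C=O)[C@H]1C(=O)OCC
F3 | step 13 | open β-hydroxy ester: C8 hydroxyl and C8-bound CH(CH3)CO2Et, free C7 hydroxyl | COc1ccc(OCC2=C[C@H](OC(C)=O)[C@H](OC(C)=O)[C@](C)([C@@H](OC(C)=O)CCC(C)=C)[C@H]2[C@H](OC(C)=O)[C@](O)([C@@H](C)C(=O)OCC)[C@@H](O)C=C)cc1
F4 | step 14 | ten-membered (5Z)-hydroxy ketone (C7–OH, C8=O) | COc1ccc(OCC4=C[C@H](OC(C)=O)[C@H](OC(C)=O)[C@]2(C)[C@@H](OC(C)=O)CC/C(C)=C\[C@H](O)C(=O)[C@@H](OC(C)=O)[C@@H]42)cc1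
F5 | step 14 | 2-bromopropanoate of F4 at O-7 | COc1ccc(OCC4=C[C@H](OC(C)=O)[C@H](OC(C)=O)[C@]2(C)[C@@H](OC(C)=O)CC/C(C)=C\[C@H](OC(=O)C(C)Br)C(=O)[C@@H](OC(C)=O)[C@@H]42)cc1
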